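**Retrosynthetic overview**

1. The route rests on ring B (C1–C2–C3–C3a–C7a): its C3H2–C2=C(CH3)2 array is the 1,4-dihydro form of the diene C3=C2–C(CH3)=CH2. That 2-isopropenyl-1H-indene is what ring-closing enyne metathesis gives from a styrene carbon (C3 on ring A) and a methyl alkyne (C2), so ring B is closed last with C1 already set.
2. After the metathesis: chromium-catalysed 1,4-hydrogenation of the diene, mild hydrolysis of the C7 acetal, then chelation-controlled cleavage of the C6 methyl ether.
3. C1–C8′ bond: stereoconvergent nickel-catalysed Negishi arylation of a racemic ring A propargylic carbonate with the ring D arylzinc sets C1 (R).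
4. Ring A piece from 2-bromo-4-methoxybenzaldehyde: Wittig vinylation, directed lithiation/formylation (C7) and acetal, Br/Li exchange/formylation, propynyl Grignard addition with carbonate capture.
5. Ring C/D piece from 2,6-dibromo-4-methylphenol and methyl (R)-glycerate: Mitsunobu inversion sets C2′ (S), MeMgBr builds the carbinol, copper-catalysed O-arylation closes ring C. Ring order: C, then B; rings A and D are bought as arenes.

Key step: step 12

Numbering used: indane C1 (stereocentre), C2, C3, C3a, C4, C5, C6 (OH), C7 (CHO), C7a; benzodioxane O1′, C2′ (stereocentre), C3′, O4′, C4a′, C5′, C6′ (CH3), C7′, C8′ (bonded to C1), C8a′. Ring A is the benzo ring of the indane, ring B its five-membered ring, ring C the dioxane ring, ring D the benzo ring of the benzodioxane.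

Assumption: methyl (R)-glycerate of high enantiomeric purity is taken as a catalogue compound. The pybox antipode that gives the (1R) epimer in step 11 is to be assigned in a pilot run with each antipode; the two outcomes are diastereomers and can be told apart.

**Route**

Step 1
Reactants: 1 2-bromo-4-methoxybenzaldehyde
Product: 2 2-bromo-4-methoxy-1-vinylbenzene
Conditions: Ph3PCH3Br, KOtBu, THF, 0 °C to rt
Reagents that add atoms: methyltriphenylphosphonium bromide, C[P+](c1ccccc1)(c1ccccc1)c1ccccc1.[Br-]
Why: Wittig methylenation of the aryl aldehyde with the non-stabilised ylide should give the styrene that later supplies C3 and the migrating methylene.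

Step 2
Reactants: 2 2-bromo-4-methoxy-1-vinylbenzene
Product: 4 2-bromo-6-methoxy-3-vinylbenzaldehyde, via aryllithium 3 (not isolated)
Conditions: LiN(i-Pr)2, THF, −78 °C; DMF, −78 to 0 °C; aq. NH4Cl
Reagents that add atoms: N,N-dimethylformamide, CN(C)C=O
Why: Directed ortho-lithiation with the lithium amide removes the most acidic ring proton, the one flanked by Br and OMe (future C7), without bromine exchange or attack on the styrene at −78 °C, and DMF formylates the aryllithium.

Step 3
Reactants: 4 2-bromo-6-methoxy-3-vinylbenzaldehyde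
Product: 5 2-(2-bromo-6-methoxy-3-vinylphenyl)-1,3-dioxolane
Conditions: HOCH2CH2OH, HC(OEt)3, p-TsOH·H2O (cat.), CH2Cl2, rt
Reagents that add atoms: ethylene glycol, OCCO
Why: Acid-catalysed acetalisation, driven at room temperature by the orthoformate as water scavenger, masks the C7 formyl group under conditions mild enough for the para-methoxystyrene.

Step 4
Reactants: 5 2-(2-bromo-6-methoxy-3-vinylphenyl)-1,3-dioxolane
Product: 7 2-(1,3-dioxolan-2-yl)-3-methoxy-6-vinylbenzaldehyde, via aryllithium 6 (not isolated)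
Conditions: n-BuLi, THF, −78 °C; DMF, −78 to 0 °C; aq. NH4Cl
Reagents that add atoms: N,N-dimethylformamide, CN(C)C=O
Why: Bromine–lithium exchange is much faster than addition of n-BuLi to the styrene at −78 °C, and formylation of the aryllithium with DMF gives the aldehyde carbon that becomes C1.

Step 5
Reactants: 7 2-(1,3-dioxolan-2-yl)-3-methoxy-6-vinylbenzaldehyde; 8 1-propynylmagnesium bromide
Product: 10 rac-1-[2-(1,3-dioxolan-2-yl)-3-methoxy-6-vinylphenyl]but-2-yn-1-yl methyl carbonate, via magnesium alkoxide 9 (not isolated)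
Conditions: THF, 0 °C; then ClCO2Me, 0 °C to rt
Reagents that add atoms: methyl chloroformate, COC(=O)Cl
Why: 1,2-Addition of the slim alkynyl Grignard reagent to the hindered aldehyde gives the racemic magnesium alkoxide, which is acylated in the same flask to the propargylic carbonate; no stereocontrol is needed here because step 11 is stereoconvergent.

Step 6
Reactants: 11 methyl (2R)-2,3-dihydroxypropanoate
Product: 12 methyl (2R)-3-[(tert-butyldimethylsilyl)oxy]-2-hydroxypropanoate
Conditions: TBSCl, imidazole, CH2Cl2, 0 °C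
Reagents that add atoms: tert-butyldimethylsilyl chloride, CC(C)(C)[Si](C)(C)Cl
Why: Selective silylation of the primary hydroxyl over the less nucleophilic α-hydroxy ester position leaves the secondary alcohol free for the next step and does not touch the stereocentre.

Step 7
Reactants: 12 methyl (2R)-3-[(tert-butyldimethylsilyl)oxy]-2-hydroxypropanoate; 13 2,6-dibromo-4-methylphenol
Product: 14 methyl (2S)-3-[(tert-butyldimethylsilyl)oxy]-2-(2,6-dibromo-4-methylphenoxy)propanoate
Conditions: PPh3, DIAD, toluene, 0 °C to rt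
Reagents that add atoms: none
Why: Mitsunobu etherification of the acidic 2,6-dibromophenol with the α-hydroxy ester runs by SN2 with inversion, which turns the (R) carbinol centre into the (S) aryl ether centre that becomes C2′.

Step 8
Reactants: 14 methyl (2S)-3-[(tert-butyldimethylsilyl)oxy]-2-(2,6-dibromo-4-methylphenoxy)propanoate
Product: 16 (2S)-2-(2,6-dibromo-4-methylphenoxy)-3-methylbutane-1,3-diol, via silyl ether carbinol 15 (not isolated)
Conditions: MeMgBr (3.5 equiv), THF, 0 °C; then HCl (1 M, MeOH/H2O), rt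
Reagents that add atoms: methylmagnesium bromide, C[Mg]Br
Why: Double Grignard addition to the ester builds the tertiary carbinol faster than the α-aryloxy centre can enolise, and acidic methanolysis in the work-up removes the primary TBS ether.

Step 9
Reactants: 16 (2S)-2-(2,6-dibromo-4-methylphenoxy)-3-methylbutane-1,3-diol
Product: 17 2-[(2S)-8-bromo-6-methyl-2,3-dihydro-1,4-benzodioxin-2-yl]propan-2-ol
Conditions: CuI (10 mol%), 1,10-phenanthroline (20 mol%), Cs2CO3, toluene, 100 °C
Reagents that add atoms: none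
Why: Copper-catalysed intramolecular Ullmann-type O-arylation by the primary alcohol closes the six-membered ring C; the two bromines are equivalent, so either closure gives the same product with the remaining bromine at C8′, and the tertiary alcohol is too hindered to compete.

Step 10
Reactants: 17 2-[(2S)-8-bromo-6-methyl-2,3-dihydro-1,4-benzodioxin-2-yl]propan-2-ol
Product: 18 ({2-[(2S)-8-bromo-6-methyl-2,3-dihydro-1,4-benzodioxin-2-yl]propan-2-yl}oxy)trimethylsilane
Conditions: TMSCl, imidazole, DMF, rt
Reagents that add atoms: chlorotrimethylsilane, C[Si](C)(C)Cl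
Why: Silylation of the tertiary alcohol removes the only acidic proton so that the aryl bromide can be metalated in the next step.

Step 11
Reactants: 10 rac-1-[2-(1,3-dioxolan-2-yl)-3-methoxy-6-vinylphenyl]but-2-yn-1-yl methyl carbonate; 18 ({2-[(2S)-8-bromo-6-methyl-2,3-dihydro-1,4-benzodioxin-2-yl]propan-2-yl}oxy)trimethylsilane
Product: 21 trimethyl[(2-{(2S)-8-[(1R)-1-[2-(1,3-dioxolan-2-yl)-3-methoxy-6-vinylphenyl]but-2-yn-1-yl]-6-methyl-2,3-dihydro-1,4-benzodioxin-2-yl}propan-2-yl)oxy]silane, via aryllithium 19 (not isolated), via arylzinc chloride 20 (not isolated)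
Conditions: 18, t-BuLi (2 equiv), THF, −78 °C; ZnCl2, −78 to 0 °C; then 10, NiCl2(MeOCH2CH2OMe) (10 mol%), indanyl-pybox (13 mol%, single antipode), DME/THF, −20 to 0 °C; aq. NH4Cl
Reagents that add atoms: none
Why: Stereoconvergent nickel/pybox-catalysed Negishi arylation of a racemic propargylic carbonate: nickel cleaves the C–O bond to a propargylic radical, so both enantiomers of 10 converge on one aryl(propargyl)nickel intermediate, and reductive elimination under control of the chiral ligand should set C1 as (R), while the remote (S) centre of ring C is a spectator and t-BuLi leaves no alkyl halide that could enter the nickel cycle.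

Step 12
Reactants: 21 trimethyl[(2-{(2S)-8-[(1R)-1-[2-(1,3-dioxolan-2-yl)-3-methoxy-6-vinylphenyl]but-2-yn-1-yl]-6-methyl-2,3-dihydro-1,4-benzodioxin-2-yl}propan-2-yl)oxy]silane
Product: 22 trimethyl[(2-{(2S)-8-[(1R)-7-(1,3-dioxolan-2-yl)-6-methoxy-2-(prop-1-en-2-yl)-1H-inden-1-yl]-6-methyl-2,3-dihydro-1,4-benzodioxin-2-yl}propan-2-yl)oxy]silane
Conditions: second-generation Grubbs catalyst RuCl2(=CHPh)(PCy3)(H2IMes) (10 mol%), CH2Cl2 (0.01 M), 40 °C, argon
Reagents that add atoms: none
Why: The ruthenium alkylidene is loaded onto the styrene carbon C3 and adds across the methyl alkyne so that C3 bonds to the proximal alkyne carbon C2; the vinylcarbene left on the distal carbon then takes a methylene from the styrene of a second substrate molecule, which forms the isopropenyl group and passes the chain on. The closest known reaction type is ruthenium-catalysed ring-closing enyne metathesis of 1,6-enynes to 1-alkenylcyclopentenes. Ring B closes in the exo mode as a five-membered ring, the endo alternative being a six-membered dihydronaphthalene that 1,6-enynes do not favour when the carbene starts on the alkene. No stereocentre is formed, and C1 is an sp3 spectator outside every metallacycle. The step needs ene-first initiation, secured by a monosubstituted styrene next to a hindered internal alkyne and by working without ethylene. It also needs a configurationally stable C1–H, secured by neutral conditions at 40 °C and by the acetal, which keeps a conjugating formyl group away from C1.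

Step 13
Reactants: 22 trimethyl[(2-{(2S)-8-[(1R)-7-(1,3-dioxolan-2-yl)-6-methoxy-2-(prop-1-en-2-yl)-1H-inden-1-yl]-6-methyl-2,3-dihydro-1,4-benzodioxin-2-yl}propan-2-yl)oxy]silane
Product: 23 trimethyl[(2-{(2S)-8-[(1R)-7-(1,3-dioxolan-2-yl)-6-methoxy-2-(propan-2-ylidene)-2,3-dihydro-1H-inden-1-yl]-6-methyl-2,3-dihydro-1,4-benzodioxin-2-yl}propan-2-yl)oxy]silane
Conditions: (η6-naphthalene)Cr(CO)3 (20 mol%), H2 (4 atm), THF, 40 °C
Reagents that add atoms: none
Why: Chromium tricarbonyl-catalysed 1,4-hydrogenation: the Cr(CO)3 fragment binds the diene in its s-cis form (both inner termini carry hydrogen and the 2,3-disubstitution favours s-cis) and delivers H2 to C3 and to the terminal methylene, which should leave the double bond at C2=C(CH3)2 without touching C1, the arenes, the acetal or the silyl ether.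

Step 14
Reactants: 23 trimethyl[(2-{(2S)-8-[(1R)-7-(1,3-dioxolan-2-yl)-6-methoxy-2-(propan-2-ylidene)-2,3-dihydro-1H-inden-1-yl]-6-methyl-2,3-dihydro-1,4-benzodioxin-2-yl}propan-2-yl)oxy]silane
Product: 24 (3R)-3-[(3S)-3-(2-hydroxypropan-2-yl)-7-methyl-2,3-dihydro-1,4-benzodioxin-5-yl]-5-methoxy-2-(propan-2-ylidene)-2,3-dihydro-1H-indene-4-carbaldehyde
Conditions: PPTS (cat.), acetone/H2O (10:1), 40 °C
Reagents that add atoms: water, O
Why: Mild acid-catalysed acetal hydrolysis releases the C7 aldehyde and cleaves the tertiary TMS ether at an acidity well below that needed to protonate the tetrasubstituted alkene.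

Step 15
Reactants: 24 (3R)-3-[(3S)-3-(2-hydroxypropan-2-yl)-7-methyl-2,3-dihydro-1,4-benzodioxin-5-yl]-5-methoxy-2-(propan-2-ylidene)-2,3-dihydro-1H-indene-4-carbaldehyde
Product: 25 Diaporindene G, (3R)-5-hydroxy-3-[(3S)-3-(2-hydroxypropan-2-yl)-7-methyl-2,3-dihydro-1,4-benzodioxin-5-yl]-2-(propan-2-ylidene)-2,3-dihydro-1H-indene-4-carbaldehyde
Conditions: MgI2·OEt2 (3 equiv), toluene/THF, 60 °C; aq. NH4Cl
Reagents that add atoms: none
Why: Chelation-controlled O-demethylation: magnesium bridges the aldehyde oxygen and the neighbouring methoxy oxygen and iodide removes the methyl group by SN2, so only the ether ortho to the carbonyl should be cleaved, under non-protic conditions that spare the dioxane ethers, the exocyclic alkene and C1.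

**Compound list**

1 | 2-bromo-4-methoxybenzaldehyde | COc1ccc(C=O)c(Br)c1 | starting material
2 | 2-bromo-4-methoxy-1-vinylbenzene | COc1ccc(C=C)c(Br)c1 | intermediate
3 | (2-bromo-6-methoxy-3-vinylphenyl)lithium | [Li]c1c(OC)ccc(C=C)c1Br | intermediate
4 | 2-bromo-6-methoxy-3-vinylbenzaldehyde | COc1ccc(C=C)c(Br)c1C=O | intermediate
5 | 2-(2-bromo-6-methoxy-3-vinylphenyl)-1,3-dioxolane | COc1ccc(C=C)c(Br)c1C1OCCO1 | intermediate
6 | [2-(1,3-dioxolan-2-yl)-3-methoxy-6-vinylphenyl]lithium | [Li]c1c(C=C)ccc(OC)c1C1OCCO1 | intermediate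
7 | 2-(1,3-dioxolan-2-yl)-3-methoxy-6-vinylbenzaldehyde | COc1ccc(C=C)c(C=O)c1C1OCCO1 | intermediate
8 | 1-propynylmagnesium bromide | CC#C[Mg]Br | starting material
9 | bromomagnesium rac-1-[2-(1,3-dioxolan-2-yl)-3-methoxy-6-vinylphenyl]but-2-yn-1-olate | CC#CC(O[Mg]Br)c1c(C=C)ccc(OC)c1C1OCCO1 | intermediate
10 | rac-1-[2-(1,3-dioxolan-2-yl)-3-methoxy-6-vinylphenyl]but-2-yn-1-yl methyl carbonate | CC#CC(OC(=O)OC)c1c(C=C)ccc(OC)c1C1OCCO1 | intermediate
11 | methyl (2R)-2,3-dihydroxypropanoate (methyl (R)-glycerate) | COC(=O)[C@H](O)CO | starting material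
12 | methyl (2R)-3-[(tert-butyldimethylsilyl)oxy]-2-hydroxypropanoate | COC(=O)[C@H](O)CO[Si](C)(C)C(C)(C)C | intermediate
13 | 2,6-dibromo-4-methylphenol | Cc1cc(Br)c(O)c(Br)c1 | starting material
14 | methyl (2S)-3-[(tert-butyldimethylsilyl)oxy]-2-(2,6-dibromo-4-methylphenoxy)propanoate | COC(=O)[C@@H](Oc1c(Br)cc(C)cc1Br)CO[Si](C)(C)C(C)(C)C | intermediate
15 | (3S)-4-[(tert-butyldimethylsilyl)oxy]-3-(2,6-dibromo-4-methylphenoxy)-2-methylbutan-2-ol | Cc1cc(Br)c(O[C@H](C(C)(C)O)CO[Si](C)(C)C(C)(C)C)c(Br)c1 | intermediate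
16 | (2S)-2-(2,6-dibromo-4-methylphenoxy)-3-methylbutane-1,3-diol | Cc1cc(Br)c(O[C@H](C(C)(C)O)CO)c(Br)c1 | intermediate
17 | 2-[(2S)-8-bromo-6-methyl-2,3-dihydro-1,4-benzodioxin-2-yl]propan-2-ol | Cc1cc(Br)c2O[C@H](C(C)(C)O)COc2c1 | intermediate
18 | ({2-[(2S)-8-bromo-6-methyl-2,3-dihydro-1,4-benzodioxin-2-yl]propan-2-yl}oxy)trimethylsilane | Cc1cc(Br)c2O[C@H](C(C)(C)O[Si](C)(C)C)COc2c1 | intermediate
19 | {(2S)-6-methyl-2-[2-(trimethylsilyloxy)propan-2-yl]-2,3-dihydro-1,4-benzodioxin-8-yl}lithium | Cc1cc([Li])c2O[C@H](C(C)(C)O[Si](C)(C)C)COc2c1 | intermediate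
20 | {(2S)-6-methyl-2-[2-(trimethylsilyloxy)propan-2-yl]-2,3-dihydro-1,4-benzodioxin-8-yl}zinc chloride | Cc1cc([Zn]Cl)c2O[C@H](C(C)(C)O[Si](C)(C)C)COc2c1 | intermediate
21 | trimethyl[(2-{(2S)-8-[(1R)-1-[2-(1,3-dioxolan-2-yl)-3-methoxy-6-vinylphenyl]but-2-yn-1-yl]-6-methyl-2,3-dihydro-1,4-benzodioxin-2-yl}propan-2-yl)oxy]silane | CC#C[C@H](c1c(C=C)ccc(OC)c1C1OCCO1)c1cc(C)cc2c1O[C@H](C(C)(C)O[Si](C)(C)C)CO2 | intermediate
22 | trimethyl[(2-{(2S)-8-[(1R)-7-(1,3-dioxolan-2-yl)-6-methoxy-2-(prop-1-en-2-yl)-1H-inden-1-yl]-6-methyl-2,3-dihydro-1,4-benzodioxin-2-yl}propan-2-yl)oxy]silane | CC(=C)C1=Cc2ccc(OC)c(C3OCCO3)c2[C@@H]1c1cc(C)cc2c1O[C@H](C(C)(C)O[Si](C)(C)C)CO2 | intermediate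
23 | trimethyl[(2-{(2S)-8-[(1R)-7-(1,3-dioxolan-2-yl)-6-methoxy-2-(propan-2-ylidene)-2,3-dihydro-1H-inden-1-yl]-6-methyl-2,3-dihydro-1,4-benzodioxin-2-yl}propan-2-yl)oxy]silane | CC(C)=C1Cc2ccc(OC)c(C3OCCO3)c2[C@@H]1c1cc(C)cc2c1O[C@H](C(C)(C)O[Si](C)(C)C)CO2 | intermediate
24 | (3R)-3-[(3S)-3-(2-hydroxypropan-2-yl)-7-methyl-2,3-dihydro-1,4-benzodioxin-5-yl]-5-methoxy-2-(propan-2-ylidene)-2,3-dihydro-1H-indene-4-carbaldehyde | CC(C)=C1Cc2ccc(OC)c(C=O)c2[C@@H]1c1cc(C)cc2c1O[C@H](C(C)(C)O)CO2 | intermediate
25 | Diaporindene G, (3R)-5-hydroxy-3-[(3S)-3-(2-hydroxypropan-2-yl)-7-methyl-2,3-dihydro-1,4-benzodioxin-5-yl]-2-(propan-2-ylidene)-2,3-dihydro-1H-indene-4-carbaldehyde | CC(C)=C1Cc2ccc(O)c(C=O)c2[C@@H]1c1cc(C)cc2c1O[C@H](C(C)(C)O)CO2 | target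

**Step count**

Total: 15 steps. Longest linear sequence: 10 steps (steps 1–5 or steps 6–10, then steps 11–15).

**Steps most likely to fail**

Step 11. The ring A aryl carries two ortho substituents, so capture of the propargylic radical by nickel may be slow. The small methyl group on the alkyne may let coupling leak to the allenyl terminus, and catalyst control at C1 may be weak. The fallback gives up catalyst control and relies on the fixed (S) centre of ring C. It sets out from 10 and 18 and comes back at 21. The arylzinc is made as in step 11 and coupled with 10 under an achiral catalyst, NiCl2(MeOCH2CH2OMe) with 4,4′-di-tert-butyl-2,2′-bipyridine, in DME/THF. The two C1 epimers are diastereomers and should be separable by preparative chromatography. This gives 21 and its epimer trimethyl[(2-{(2S)-8-[(1S)-1-[2-(1,3-dioxolan-2-yl)-3-methoxy-6-vinylphenyl]but-2-yn-1-yl]-6-methyl-2,3-dihydro-1,4-benzodioxin-2-yl}propan-2-yl)oxy]silane F1, which is set aside.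

Step 12. The hindered internal alkyne next to a diaryl-substituted carbon may not turn over. Closure may run through the methylidene (alkyne-first) path to the six-membered endo diene, or free PCy3 may promote a 1,3-shift of the indene C1–H. The fallback leaves ruthenium carbene chemistry. It sets out from 21 and comes back at 22. PtCl2 (10 mol%) in toluene at 80 °C activates the alkyne as a π-acid; attack of the styrene gives a cyclopropyl platinum carbene, and single-cleavage skeletal rearrangement of this 1,6-enyne should give the same 2-isopropenyl indene 22 without any phosphine present. The fallback makes no new compound (F0).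

Step 15. The exocyclic C2=C(CH3)2 double bond may migrate into conjugation with ring A under warm Lewis acid, which would also erase C1, or ether cleavage may stay incomplete. The fallback reorders the unmasking so that the methyl ether is cleaved before ring B and the isopropylidene exist. It sets out from 21 and comes back at 25.
- Hydrolysis of 21 with PPTS in acetone/H2O gives 2-{(1R)-1-[(3S)-3-(2-hydroxypropan-2-yl)-7-methyl-2,3-dihydro-1,4-benzodioxin-5-yl]but-2-yn-1-yl}-6-methoxy-3-vinylbenzaldehyde F2.
- MgI2·OEt2 in toluene/THF at 60 °C then gives 6-hydroxy-2-{(1R)-1-[(3S)-3-(2-hydroxypropan-2-yl)-7-methyl-2,3-dihydro-1,4-benzodioxin-5-yl]but-2-yn-1-yl}-3-vinylbenzaldehyde F3.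
- Ring-closing enyne metathesis with the second-generation Grubbs catalyst RuCl2(=CHPh)(PCy3)(H2IMes) gives (1R)-6-hydroxy-1-[(3S)-3-(2-hydroxypropan-2-yl)-7-methyl-2,3-dihydro-1,4-benzodioxin-5-yl]-2-(prop-1-en-2-yl)-1H-indene-7-carbaldehyde F4.
- The neutral 1,4-hydrogenation with (η6-naphthalene)Cr(CO)3 and H2 then ends the synthesis at 25.
- With the ortho formyl group free, C1–H is more acidic, so every operation after the hydrolysis must stay free of base.

Further compounds
F1 | step 11 | trimethyl[(2-{(2S)-8-[(1S)-1-[2-(1,3-dioxolan-2-yl)-3-methoxy-6-vinylphenyl]but-2-yn-1-yl]-6-methyl-2,3-dihydro-1,4-benzodioxin-2-yl}propan-2-yl)oxy]silane | CC#C[C@@H](c1c(C=C)ccc(OC)c1C1OCCO1)c1cc(C)cc2c1O[C@H](C(C)(C)O[Si](C)(C)C)CO2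
F0 | step 12 | none | none
F2 | step 15 | 2-{(1R)-1-[(3S)-3-(2-hydroxypropan-2-yl)-7-methyl-2,3-dihydro-1,4-benzodioxin-5-yl]but-2-yn-1-yl}-6-methoxy-3-vinylbenzaldehyde | CC#C[C@H](c1c(C=C)ccc(OC)c1C=O)c1cc(C)cc2c1O[C@H](C(C)(C)O)CO2
F3 | step 15 | 6-hydroxy-2-{(1R)-1-[(3S)-3-(2-hydroxypropan-2-yl)-7-methyl-2,3-dihydro-1,4-benzodioxin-5-yl]but-2-yn-1-yl}-3-vinylbenzaldehyde | CC#C[C@H](c1c(C=C)ccc(O)c1C=O)c1cc(C)cc2c1O[C@H](C(C)(C)O)CO2
F4 | step 15 | (1R)-6-hydroxy-1-[(3S)-3-(2-hydroxypropan-2-yl)-7-methyl-2,3-dihydro-1,4-benzodioxin-5-yl]-2-(prop-1-en-2-yl)-1H-indene-7-carbaldehyde | CC(=C)C1=Cc2ccc(O)c(C=O)c2[C@@H]1c1cc(C)cc2c1O[C@H](C(C)(C)O)CO2
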